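The earlier runs and the new flask come from a simulation with constants of no real substance; the scatter is artificial.

The constant I look for in Thursday's run is the pace at which product appears, in percent of the charge. The flasks and the questions are these.

| setting | Thursday's | spring | summer |
|---|---|---|---|
| left-handed substrate | 0.040 M | 0.020 M | 0.020 M |
| right-handed substrate | 0.040 M | 0.020 M | 0.020 M |
| gas | 4.9 mM (held) | 4.9 mM (held) | 4.9 mM (held) |
| free catalyst | 15 mol% | 15 mol% | 15 mol% |
| remark | run made earlier |  |  |
| time |  | 3.0 d | 10 d |

Thursday's run (percent of the left-handed substrate and right-handed substrate together charged)

| time / h | left-handed product / % | right-handed product / % | left-handed substrate / % |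
|---|---|---|---|
| 2.50 | 1.1 | 1.6 | 49.1 |
| 5.00 | 1.1 | 2.6 | 48.2 |
| 8.00 | 2.1 | 3.7 | 47.7 |
| 10.0 | 2.8 | 4.7 | 47.3 |
| 12.0 | 3.0 | 5.2 | 46.1 |
| 15.0 | 4.1 | 6.5 | 46.0 |

(readings scatter by 0.3 percentage points)

- free catalyst is single-handed; left-handed substrate and right-handed substrate are mirror images of each other, charged as a racemate, each of them at the stated concentration
- the numbers in the tables scatter by 0.3 percentage points (one standard deviation)
- at the start none of the gas is in solution
- an excess is the difference of the two amounts in percent of their sum
- an excess is below zero if the other one leads
- no earlier run changes the charge of free catalyst; that part of a forecast is a guess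

1. which of the two ends with the higher excess of left-handed product over right-handed product in the product ("neither" if they lie within 2 percentage points) (spring / summer / neither)
2. excess of left-handed product over right-handed product in the product at the end, spring
3. excess of left-handed product over right-handed product in the product at the end, summer

[gas] is held, so the racemate is the limiting reagent, and I keep a ledger of it. Each mole stands as substrate, as product of its own hand, or bound on the catalyst, an entry Thursday's table does not read. At 15.0 h in Thursday's run, the left-handed side reads:

left-handed substrate + left-handed product = 46.0% + 4.1% = 50.1%

That side of the books balances within the scatter, but Thursday's run does not read right-handed substrate, so the right-handed side stays unchecked. The product entries grow about evenly, so I freeze their pace. My clearing time is the time that pace needs to turn the whole charge into product: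

clearing time = 15.0 h / (4.1% + 6.5%) = 5.90 d

Spring and summer have half the concentrations at the same loading. I assume each catalyst keeps its pace, so the percent pace and the clearing time carry over.

In spring, my reckoning gives 50.9% of the charge as product, with the excess near Thursday's reading of −22.6%. Summer lasts 1.69 clearing times, longer than the books need. Both product entries then approach half the charge, and I expect an excess near zero.

The forecast differs for summer. It gives −21% for spring and −16% for summer, so summer ends higher: “The longer run erodes the excess toward zero as the slower enantiomer catches up”.

The flask gives −21.7% in spring and −4.14% in summer, so summer ends higher, and the forecast's summer value lies 12 percentage points below the flask's.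

    free catalyst + left-handed substrate ⇌ catalyst intermediate A (K = 70.0 L mol⁻¹, k = 190 L mol⁻¹ min⁻¹)
    free catalyst + right-handed substrate ⇌ catalyst intermediate B (K = 1400 L mol⁻¹, k = 54.0 L mol⁻¹ min⁻¹)
    partner + catalyst intermediate A → free catalyst + left-handed product (k = 2.10 L mol⁻¹ min⁻¹)
    partner + catalyst intermediate B → free catalyst + right-handed product (k = 0.240 L mol⁻¹ min⁻¹)
    partner + free catalyst → spent catalyst (k = 0.150 L mol⁻¹ min⁻¹)
    gas ⇌ partner, rate k6*(csat - [partner]) (kL = 0.700 min⁻¹)
    free catalyst ⇌ dormant form (K = 1.70, k = 0.00150 min⁻¹)

In summer at 5.00 d, product stands at 72.7%, less than the 84.7% my clearing time gives, while catalyst intermediate B, the resting state, holds 34.8% of the catalyst. At 10.0 d, summer's product stands at 94.2%, with 0.767% right-handed substrate and 4.78% left-handed substrate left, and spent catalyst holds 81.2% of the catalyst.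

The neighbour flask is summer with 3.8 mol% of free catalyst. Scaling the clearing time with the loading, which is a guess, gives 23.3 d, so 10 d covers 42.9% of it and the books stay open. That flask holds 34.0% as product and ends at −30.1%.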